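| setting | summer | autumn | winter | flask |
|---|---|---|---|---|
| substrate | 0.50 mM | 2 mM | 1 mM | 1.0 mM |
| reagent | 0.50 equiv | 0.50 equiv | 1 equiv | 0.500 equiv |
| capture agent | 0.30 mM | 0.30 mM | 0.30 mM | 0.300 mM |
| remark | run made earlier | run made earlier | run made earlier |  |
| time |  |  |  | 4.0 min |

| run | time / min | mono adduct / % | bis adduct / % | substrate / % |
|---|---|---|---|---|
| summer | 0.200 | 35.5 | 5.7 | 55.1 |
| summer | 0.333 | 34.4 | 5.4 | 55.4 |
| summer | 0.417 | 32.6 | 5.3 | 55.7 |
| summer | 0.667 | 29.6 | 5.3 | 55.8 |
| summer | 1.00 | 26.8 | 5.4 | 55.5 |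
| summer | 1.50 | 22.2 | 5.6 | 55.8 |
| summer | 2.50 | 16.6 | 5.7 | 55.9 |
| autumn | 0.333 | 34.2 | 5.5 | 55.4 |
| autumn | 0.667 | 31.1 | 5.6 | 55.2 |
| autumn | 1.00 | 29.5 | 4.9 | 55.5 |
| autumn | 1.33 | 28.3 | 5.0 | 55.1 |
| autumn | 1.50 | 27.6 | 5.1 | 55.8 |
| autumn | 2.00 | 26.9 | 5.4 | 55.2 |
| autumn | 2.50 | 25.5 | 5.9 | 55.3 |
| winter | 0.200 | 49.4 | 23.4 | 22.9 |
| winter | 0.667 | 42.5 | 23.3 | 22.8 |
| winter | 1.00 | 39.2 | 22.8 | 23.1 |
| winter | 1.50 | 35.2 | 23.3 | 22.8 |
| winter | 2.50 | 30.2 | 22.6 | 23.0 |

(standard deviation of a reading: 0.3 percentage points)

- reactions considered so far: reagent + mono adduct -> bis adduct; substrate + reagent -> mono adduct; mono adduct + capture agent -> trapped intermediate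

- equivalents of reagent to substrate, everything else as given, that leave most mono adduct at 4.0 min
- the amount of mono adduct then, in percent of the substrate charged
- the amount of mono adduct with the amounts as given

If the substrate and bis adduct readings stay flat from the first sample on, the additions are over by 0.200 min, and afterwards mono adduct drains into capture agent, one for one. Two amounts then stand against each other. The summer readings at 1.00 min leave 39.1% of the substrate as mono adduct before any trapping, and the flask at this equivalent is taken to share that split. It therefore starts its drain with 0.391 mM mono adduct against 0.300 mM capture agent, which is the limiting reagent of the drain.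

Each trapping removes one of each, so [mono adduct] − [capture agent] holds still at 0.0910 mM, the excess. In logarithms, ln([mono adduct]/[capture agent]) then climbs in a straight line with slope k times the excess. The last summer reading, where the excess is negative, gives k = 1.48 L mmol⁻¹ min⁻¹. By 4.0 min the flask's ratio reaches 2.23, which this reckoning turns into 16.5% mono adduct.

The forecast, noting “Autumn levels off as the capture agent runs out”, gave 16.3% for the flask, and 27.2% at 1.02 equiv.

The flask gives 16.4%, and 27.4% at 1.02 equiv.

    reagent + mono adduct → bis adduct (k = 1200 L mol⁻¹ s⁻¹)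
    substrate + reagent → mono adduct (k = 2900 L mol⁻¹ s⁻¹)
    mono adduct + capture agent → trapped intermediate (k = 25.0 L mol⁻¹ s⁻¹)

The trapping step takes the flask from 39.0% to 16.4%, the largest single effect on its mono adduct. Left for 40.0 min, with capture agent down to 0.101% of its charge, the flask keeps 9.10%, the reckoned excess being 9.10% of its substrate. In the neighbour with 0.60 mM substrate the sign turns, capture agent leading by a reckoned 0.0654 mM, and that neighbour shows 0.0655 mM.

The data were computed for substances that don't exist.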